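**Retrosynthetic overview** (elemane numbering: ring C5–C10; C10 carries CH3 C14 and vinyl C1=C2; C5 carries C4(=C3)C15; lactone O–C8/C7–C11(=C13)–C12)
1. Late operations (C15 aldehyde by allylic oxidation of the C4 isopropenyl group, angelate on O9, C13 methylenation) lead back to a 9α‑hydroxy‑6β‑silyloxy‑elema‑1,3‑dien‑12,8α‑olide.
2. Key disconnection C9–C10: the homoallylic alcohol O–C9–C10(CH3)–C1=C2 inside the cyclohexane C5–C10, whose chair is locked by the trans‑fused γ‑lactone on C7–C8, is the retron of an intramolecular allylboration of a C9 aldehyde by a (Z)‑γ,γ‑disubstituted allylboronate (B–C2–C1=C10).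
3. The (Z)‑allylboronate comes from a temporary seven‑membered O6–B ring: boron‑tethered ring‑closing metathesis of the C6 carbinol onto one of two diastereotopic isopropenyl groups at C5, which adds C1–C2 and fixes the olefin geometry and C5.
4. The bis‑isopropenyl carbinol (C5–C6 bond, C6 configuration) comes from a reagent‑controlled pentadienylboration of a β‑formyl lactone; the lactone carbons C12, C11, C7, C8, C9 are the chiral‑pool unit (R)‑5‑(hydroxymethyl)oxolan‑2‑one, elaborated by butenolide formation, trans vinyl‑cuprate addition and ozonolysis.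
5. Ring order: γ‑lactone (chiral pool, kept throughout) → temporary oxaborepine (made and opened in step 9) → cyclohexane (step 11).

Key step: step 11

Assumption: (R)‑5‑(hydroxymethyl)oxolan‑2‑one (the D‑glutamic‑acid‑derived lactone), 2,4‑dimethylpenta‑1,3‑diene, angelic acid and (−)‑B‑methoxydiisopinocampheylborane (from (+)‑α‑pinene) are commercial.

Step 1
Reactants: 1 (5R)-5-(hydroxymethyl)oxolan-2-one
Product: 2 (5R)-5-{[(triethylsilyl)oxy]methyl}oxolan-2-one
Conditions: Et3SiCl, imidazole, CH2Cl2, 0 °C → rt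
Reagents that add atoms: chlorotriethylsilane, CC[Si](Cl)(CC)CC
Why: Standard silylation of the primary alcohol; the triethylsilyl ether is chosen because a primary Et3Si ether can later be oxidised directly to the aldehyde under Swern conditions, and no stereocentre is touched.

Step 2
Reactants: 2 (5R)-5-{[(triethylsilyl)oxy]methyl}oxolan-2-one
Product: 3 (5R)-3-(phenylselanyl)-5-{[(triethylsilyl)oxy]methyl}oxolan-2-one (C3 epimers)
Conditions: LDA, THF, −78 °C; PhSeBr, −78 °C
Reagents that add atoms: phenylselanyl bromide, Br[Se]c1ccccc1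
Why: α‑Selenenylation of the lactone lithium enolate; the new centre at C3 is destroyed in the next step, so its configuration does not matter.

Step 3
Reactants: 3 (5R)-3-(phenylselanyl)-5-{[(triethylsilyl)oxy]methyl}oxolan-2-one
Product: 5 (5R)-5-{[(triethylsilyl)oxy]methyl}furan-2(5H)-one, via selenoxide 4 (not isolated)
Conditions: 30 % H2O2, pyridine, CH2Cl2, 0 °C → rt
Reagents that add atoms: none
Why: Oxidation to the selenoxide and spontaneous syn‑elimination gives the butenolide; the C8 stereocentre (γ‑carbon) is not touched under these buffered conditions.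

Step 4
Reactants: 5 (5R)-5-{[(triethylsilyl)oxy]methyl}furan-2(5H)-one
Product: 7 (4S,5R)-4-ethenyl-5-{[(triethylsilyl)oxy]methyl}oxolan-2-one, via silyl ketene acetal 6 (not isolated)
Conditions: CH2=CHMgBr, CuBr·SMe2 (10 mol %), Me3SiCl, THF, −78 °C; then aq. NH4Cl
Reagents that add atoms: vinylmagnesium bromide, C=C[Mg]Br
Why: Copper‑catalysed, Me3SiCl‑accelerated conjugate addition of the vinyl Grignard reagent to the butenolide occurs anti to the silyloxymethyl group, which sets C7 trans to C8 (the later trans lactone fusion).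

Step 5
Reactants: 7 (4S,5R)-4-ethenyl-5-{[(triethylsilyl)oxy]methyl}oxolan-2-one
Product: 9 (2R,3R)-5-oxo-2-{[(triethylsilyl)oxy]methyl}oxolane-3-carbaldehyde, via ozonide 8 (not isolated)
Conditions: O3, CH2Cl2, −78 °C; PPh3, −78 °C → rt; crude aldehyde used at once
Reagents that add atoms: ozone, [O-][O+]=O
Why: Ozonolysis with reductive work‑up reveals the C6 aldehyde; the trans aldehyde is the thermodynamically preferred epimer and is used without base or chromatography to avoid β‑elimination of the lactone oxygen.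

Step 6
Reactants: 10 2,4-dimethylpenta-1,3-diene
Product: 12 B-(2,4-dimethylpenta-2,4-dien-1-yl)diisopinocampheylborane (kept as a solution at −78 °C), via potassium pentadienide 11 (not isolated)
Conditions: KOt-Bu, n-BuLi, THF, −78 → 0 °C; (−)-Ipc2BOMe, −78 °C; BF3·OEt2, −78 °C
Reagents that add atoms: (−)-B-methoxydiisopinocampheylborane, COB([C@@H]1C[C@@H]2C[C@@H](C2(C)C)[C@H]1C)[C@@H]1C[C@@H]2C[C@@H](C2(C)C)[C@H]1C
Why: Metalation with Schlosser base gives the symmetrical pentadienyl potassium, which is trapped by the methoxyborane as the ate complex and converted by BF3 into the allylic borane (Brown protocol for substituted allylboranes).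

Step 7
Reactants: 9 (2R,3R)-5-oxo-2-{[(triethylsilyl)oxy]methyl}oxolane-3-carbaldehyde; 12 B-(2,4-dimethylpenta-2,4-dien-1-yl)diisopinocampheylborane
Product: 14 (4S,5R)-4-[(1S)-1-hydroxy-3-methyl-2-(prop-1-en-2-yl)but-3-en-1-yl]-5-{[(triethylsilyl)oxy]methyl}oxolan-2-one, via borinate 13 (not isolated)
Conditions: THF/Et2O, −78 °C; then HOCH2CH2NH2, −78 °C → rt, filtration
Reagents that add atoms: none
Why: Brown allylboration through a Zimmerman–Traxler chair at the central (γ) carbon of the pentadienyl unit gives the bis‑isopropenyl carbinol; the isopinocampheyl groups from (+)‑α‑pinene direct attack to the Si face of the aldehyde (C6 S), no stereocentre arises at C5 because both arms end as identical isopropenyl groups (so the E/Z mixture of the reagent is immaterial), and the non‑basic ethanolamine work‑up avoids translactonisation to O6.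

Step 8
Reactants: 15 allylmagnesium bromide
Product: 16 diisopropyl allylboronate
Conditions: B(Oi-Pr)3, Et2O, −78 °C → rt; HCl (1 equiv, Et2O), 0 °C; distillation
Reagents that add atoms: triisopropyl borate, CC(C)OB(OC(C)C)OC(C)C
Why: Addition of the Grignard reagent to the borate and protonolysis of the ate complex gives the exchange‑labile allylboronic ester needed for the tether.

Step 9
Reactants: 14 (4S,5R)-4-[(1S)-1-hydroxy-3-methyl-2-(prop-1-en-2-yl)but-3-en-1-yl]-5-{[(triethylsilyl)oxy]methyl}oxolan-2-one; 16 diisopropyl allylboronate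
Product: 19 (4S,5R)-4-[(1S,2S,3Z)-1-hydroxy-3-methyl-2-(prop-1-en-2-yl)-5-(4,4,5,5-tetramethyl-1,3,2-dioxaborolan-2-yl)pent-3-en-1-yl]-5-{[(triethylsilyl)oxy]methyl}oxolan-2-one, via mixed boronic ester 17 (not isolated), via cyclic allylboronate 18 (not isolated)
Conditions: 16 (1.5 equiv), 4 Å MS, CH2Cl2, rt, then evaporation of i-PrOH; Grubbs II catalyst (10 mol %), CH2Cl2 (5 mM), 40 °C; pinacol, rt
Reagents that add atoms: pinacol, CC(C)(O)C(C)(C)O
Why: Boron‑tethered ring‑closing metathesis (temporary boron tether) closes a seven‑membered cyclic allylboronate whose ring forces the (Z)‑olefin (C5 cis to CH2B); of the two diastereotopic isopropenyl groups the one that leaves the spectator isopropenyl and the lactonyl group trans‑pseudo‑equatorial (reactive rotamer with H5 between O6 and C7) should close preferentially, which sets C5, and pinacol then exchanges the tether for the stable pinacol ester and frees O6–H.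

Step 10
Reactants: 19 (Z)-allylboronate alcohol
Product: 20 (4R,5R)-4-[(1S,2S,3Z)-3-methyl-2-(prop-1-en-2-yl)-5-(4,4,5,5-tetramethyl-1,3,2-dioxaborolan-2-yl)-1-[(triethylsilyl)oxy]pent-3-en-1-yl]-5-{[(triethylsilyl)oxy]methyl}oxolan-2-one
Conditions: Et3SiOTf, 2,6-lutidine, CH2Cl2, −78 °C
Reagents that add atoms: triethylsilyl trifluoromethanesulfonate, CC[Si](CC)(CC)OS(=O)(=O)C(F)(F)F
Why: Silyl triflate silylation of the hindered secondary C6 alcohol; the pinacol allylboronate is inert to the buffered silylating agent, and protecting O6 removes the risk of translactonisation and later differentiates O6 from O9.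

Step 11
Reactants: 20 bis(triethylsilyl) ether of the (Z)-allylboronate
Product: 23 9α-hydroxy-6β-(triethylsilyloxy)elema-1,3-dien-12,8α-olide (5αH,7αH,8βH,10β-CH3), via aldehyde 21 (not isolated), via boryl ether 22 (not isolated)
Conditions: (COCl)2, DMSO, CH2Cl2, −78 → −30 °C; i-Pr2NEt, −78 °C → rt; then 5 mM in CH2Cl2, rt → 35 °C; aq. NaHCO3/triethanolamine work-up
Reagents that add atoms: none
Why: Activated DMSO converts the primary triethylsilyl ether selectively (the secondary C6 ether is inert) into the alkoxysulfonium salt and then the C9 aldehyde 21, whose oxygen binds the pinacol boronate so that the allyl group is transferred through a six‑membered Zimmerman–Traxler chair with allylic transposition (C9–C10 forms, the C1=C2 vinyl group appears, boron ends on O9). The closest known reactions are the Swern oxidation of primary triethylsilyl ethers and the intramolecular allylboration of ω‑formyl allylboronates to 2‑vinylcycloalkanols. The cyclohexane C5–C10 closes in a 6‑exo‑trig mode at the carbonyl (C=O and the allyl π bond both exocyclic), the Zimmerman–Traxler ring being cis‑fused to the forming chair. C10 is controlled by the chair that the trans‑fused lactone and the equatorial isopropenyl group at C5 lock: the aldehyde substituent C8 must be equatorial in the Zimmerman–Traxler ring, which places C1 (vinyl) equatorial and the methyl group axial (β). C9 is controlled by the (Z) geometry fixed in step 9: C5 cis to CH2B is axial in the Zimmerman–Traxler ring, which puts O9 axial (α), trans to the methyl and cis to the vinyl group. The step needs chair over boat allyl transfer and intra‑ over intermolecular allylation; the first is secured by the rigid lactone‑fused chair (its only strain, the 1,3‑diaxial CH3/OSiEt3 contact, involves the smallest C10 substituent and is also present in the target), the second by high dilution.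

Step 12
Reactants: 23 9α-hydroxy-6β-(triethylsilyloxy)elema-1,3-dien-12,8α-olide
Product: 24 13-(dimethylamino)-9α-hydroxy-6β-(triethylsilyloxy)elema-1,3-dien-12,8α-olide (C11 epimers)
Conditions: LDA (2.3 equiv), THF, −78 °C; CH2=NMe2+ I−, −78 → 0 °C
Reagents that add atoms: Eschenmoser's salt (N,N-dimethylmethyleneiminium iodide), C=[N+](C)C.[I-]
Why: Mannich reaction of the lactone enolate (formed next to the C9 lithium alkoxide, which cannot reach C12 across the ring) with Eschenmoser's salt; the new C11 centre is removed in the next step.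

Step 13
Reactants: 24 13-(dimethylamino) lactone
Product: 26 9α-hydroxy-6β-(triethylsilyloxy)elema-1,3,11(13)-trien-12,8α-olide, via ammonium iodide 25 (not isolated)
Conditions: MeI, MeOH, rt; then aq. NaHCO3/CH2Cl2, rt
Reagents that add atoms: none
Why: Quaternisation and mild‑base E1cB elimination of trimethylamine install the α‑methylene lactone; O6 stays silylated so the weak base cannot trigger lactone migration.

Step 14
Reactants: 26 9α-hydroxy-6β-(triethylsilyloxy)elema-1,3,11(13)-trien-12,8α-olide; 27 angelic acid [(Z)-2-methylbut-2-enoic acid]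
Product: 29 9α-angeloyloxy-6β-(triethylsilyloxy)elema-1,3,11(13)-trien-12,8α-olide, via mixed anhydride 28 (not isolated)
Conditions: 27, 2,4,6-Cl3C6H2COCl, Et3N, toluene, rt; then 26, toluene, 80 °C (no DMAP)
Reagents that add atoms: none
Why: Yamaguchi esterification; the alcohol attacks the less hindered angeloyl carbonyl of the mixed anhydride, and omitting nucleophilic catalysts keeps the (Z) geometry of the angelate.

Step 15
Reactants: 29 9α-angeloyloxy-6β-(triethylsilyloxy)elema-1,3,11(13)-trien-12,8α-olide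
Product: 30 9α-angeloyloxy-15-hydroxy-6β-(triethylsilyloxy)elema-1,3,11(13)-trien-12,8α-olide
Conditions: SeO2 (0.5 equiv), t-BuOOH, CH2Cl2, rt
Reagents that add atoms: selenium dioxide, O=[Se]=O; tert-butyl hydroperoxide (terminal oxidant), CC(C)(C)OO
Why: Selenium dioxide allylic oxidation (ene reaction then [2,3] shift) attacks the methyl group of the isopropenyl unit, the only electron‑rich olefin with allylic hydrogens (the vinyl group has none, the methylene lactone and the angelate are electron‑poor); any enal formed by over‑oxidation converges in the next step.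

Step 16
Reactants: 30 15-hydroxy compound
Product: 31 9α-angeloyloxy-15-oxo-6β-(triethylsilyloxy)elema-1,3,11(13)-trien-12,8α-olide
Conditions: Dess–Martin periodinane, NaHCO3, CH2Cl2, 0 °C
Reagents that add atoms: none
Why: Dess–Martin oxidation of the only free (allylic, primary) alcohol gives the 2‑substituted acrolein under neutral conditions.

Step 17
Reactants: 31 6-O-triethylsilyl ether of the target
Product: 32 9α-angeloyloxy-6β-hydroxy-15-oxoelema-1,3,11(13)-trien-12,8α-olide (target, CNP0320538.1)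
Conditions: HF·pyridine, pyridine, THF, 0 °C
Reagents that add atoms: none
Why: Buffered fluoride desilylation frees O6–H without base, which avoids translactonisation from O8 to O6 and conjugate additions to the three acceptor olefins.

**Compound list**
1 | (5R)-5-(hydroxymethyl)oxolan-2-one | O=C1CC[C@H](CO)O1 | starting material
2 | (5R)-5-{[(triethylsilyl)oxy]methyl}oxolan-2-one | O=C1CC[C@H](CO[Si](CC)(CC)CC)O1 | intermediate
3 | (5R)-3-(phenylselanyl)-5-{[(triethylsilyl)oxy]methyl}oxolan-2-one (C3 epimers) | O=C1C([Se]c2ccccc2)C[C@H](CO[Si](CC)(CC)CC)O1 | intermediate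
4 | selenoxide of 3 | O=C1C([Se](=O)c2ccccc2)C[C@H](CO[Si](CC)(CC)CC)O1 | intermediate (not isolated)
5 | (5R)-5-{[(triethylsilyl)oxy]methyl}furan-2(5H)-one | O=C1C=C[C@H](CO[Si](CC)(CC)CC)O1 | intermediate
6 | 4,5-trans-4-ethenyl-5-{[(triethylsilyl)oxy]methyl}-2-(trimethylsilyloxy)-4,5-dihydrofuran (silyl ketene acetal of 7) | C=C[C@@H]1C=C(O[Si](C)(C)C)O[C@H]1CO[Si](CC)(CC)CC | intermediate (not isolated)
7 | (4S,5R)-4-ethenyl-5-{[(triethylsilyl)oxy]methyl}oxolan-2-one | O=C1C[C@@H](C=C)[C@H](CO[Si](CC)(CC)CC)O1 | intermediate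
8 | secondary ozonide (1,2,4-trioxolane) of 7 | O=C1C[C@@H](C2OCOO2)[C@H](CO[Si](CC)(CC)CC)O1 | intermediate (not isolated)
9 | (2R,3R)-5-oxo-2-{[(triethylsilyl)oxy]methyl}oxolane-3-carbaldehyde | O=C1C[C@@H](C=O)[C@H](CO[Si](CC)(CC)CC)O1 | intermediate
10 | 2,4-dimethylpenta-1,3-diene | CC(C)=CC(C)=C | starting material
11 | potassium 2,4-dimethylpentadienide | [K+].[CH2-]C(C)=CC(C)=C | intermediate (not isolated)
12 | B-(2,4-dimethylpenta-2,4-dien-1-yl)diisopinocampheylborane (Ipc from (+)-α-pinene) | C=C(C)C=C(C)CB([C@@H]1C[C@@H]2C[C@@H](C2(C)C)[C@H]1C)[C@@H]1C[C@@H]2C[C@@H](C2(C)C)[C@H]1C | intermediate (used in solution)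
13 | O6-diisopinocampheylboryl ether (borinate) of 14 | O=C1C[C@@H]([C@@H](OB([C@@H]2C[C@@H]3C[C@@H](C3(C)C)[C@H]2C)[C@@H]2C[C@@H]3C[C@@H](C3(C)C)[C@H]2C)C(C(C)=C)C(C)=C)[C@H](CO[Si](CC)(CC)CC)O1 | intermediate (not isolated)
14 | (4S,5R)-4-[(1S)-1-hydroxy-3-methyl-2-(prop-1-en-2-yl)but-3-en-1-yl]-5-{[(triethylsilyl)oxy]methyl}oxolan-2-one | O=C1C[C@@H]([C@@H](O)C(C(C)=C)C(C)=C)[C@H](CO[Si](CC)(CC)CC)O1 | intermediate
15 | allylmagnesium bromide | C=CC[Mg]Br | starting material
16 | diisopropyl allylboronate | C=CCB(OC(C)C)OC(C)C | intermediate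
17 | mixed allyl isopropyl boronic ester of 14 (O6–B) | O=C1C[C@@H]([C@@H](OB(CC=C)OC(C)C)C(C(C)=C)C(C)=C)[C@H](CO[Si](CC)(CC)CC)O1 | intermediate (not isolated)
18 | 6,7-trans-2-isopropoxy-5-methyl-6-(prop-1-en-2-yl)-7-[(2R,3S)-5-oxo-2-{[(triethylsilyl)oxy]methyl}oxolan-3-yl]-2,3,6,7-tetrahydro-1,2-oxaborepine | O=C1C[C@@H]([C@H]2OB(OC(C)C)CC=C(C)[C@@H]2C(C)=C)[C@H](CO[Si](CC)(CC)CC)O1 | intermediate (not isolated)
19 | (4S,5R)-4-[(1S,2S,3Z)-1-hydroxy-3-methyl-2-(prop-1-en-2-yl)-5-(4,4,5,5-tetramethyl-1,3,2-dioxaborolan-2-yl)pent-3-en-1-yl]-5-{[(triethylsilyl)oxy]methyl}oxolan-2-one | O=C1C[C@@H]([C@@H](O)[C@@H](C(C)=C)/C(C)=C\CB2OC(C)(C)C(C)(C)O2)[C@H](CO[Si](CC)(CC)CC)O1 | intermediate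
20 | (4R,5R)-4-[(1S,2S,3Z)-3-methyl-2-(prop-1-en-2-yl)-5-(4,4,5,5-tetramethyl-1,3,2-dioxaborolan-2-yl)-1-[(triethylsilyl)oxy]pent-3-en-1-yl]-5-{[(triethylsilyl)oxy]methyl}oxolan-2-one | O=C1C[C@@H]([C@@H](O[Si](CC)(CC)CC)[C@@H](C(C)=C)/C(C)=C\CB2OC(C)(C)C(C)(C)O2)[C@H](CO[Si](CC)(CC)CC)O1 | intermediate
21 | C9 aldehyde of 20 (2,3-trans-5-oxo-3-substituted oxolane-2-carbaldehyde) | O=C1C[C@@H]([C@@H](O[Si](CC)(CC)CC)[C@@H](C(C)=C)/C(C)=C\CB2OC(C)(C)C(C)(C)O2)[C@H](C=O)O1 | intermediate (not isolated)
22 | 9-O-(4,4,5,5-tetramethyl-1,3,2-dioxaborolan-2-yl) ether of 23 | C=C[C@]1(C)[C@H](OB3OC(C)(C)C(C)(C)O3)[C@@H]2OC(=O)C[C@H]2[C@@H](O[Si](CC)(CC)CC)[C@H]1C(C)=C | intermediate (not isolated)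
23 | 9α-hydroxy-6β-(triethylsilyloxy)elema-1,3-dien-12,8α-olide [(3aR,4S,5S,6S,7S,7aR)-6-ethenyl-7-hydroxy-6-methyl-5-(prop-1-en-2-yl)-4-[(triethylsilyl)oxy]hexahydro-1-benzofuran-2(3H)-one] | C=C[C@]1(C)[C@H](O)[C@@H]2OC(=O)C[C@H]2[C@@H](O[Si](CC)(CC)CC)[C@H]1C(C)=C | intermediate
24 | 13-(dimethylamino)-9α-hydroxy-6β-(triethylsilyloxy)elema-1,3-dien-12,8α-olide (C11 epimers) | C=C[C@]1(C)[C@H](O)[C@@H]2OC(=O)C(CN(C)C)[C@H]2[C@@H](O[Si](CC)(CC)CC)[C@H]1C(C)=C | intermediate
25 | N-methyl ammonium iodide of 24 | C=C[C@]1(C)[C@H](O)[C@@H]2OC(=O)C(C[N+](C)(C)C)[C@H]2[C@@H](O[Si](CC)(CC)CC)[C@H]1C(C)=C.[I-] | intermediate (not isolated)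
26 | 9α-hydroxy-6β-(triethylsilyloxy)elema-1,3,11(13)-trien-12,8α-olide | C=C[C@]1(C)[C@H](O)[C@@H]2OC(=O)C(=C)[C@H]2[C@@H](O[Si](CC)(CC)CC)[C@H]1C(C)=C | intermediate
27 | angelic acid [(Z)-2-methylbut-2-enoic acid] | C/C=C(/C)C(=O)O | starting material
28 | angelic 2,4,6-trichlorobenzoic anhydride | C/C=C(/C)C(=O)OC(=O)c1c(Cl)cc(Cl)cc1Cl | intermediate (not isolated)
29 | 9α-angeloyloxy-6β-(triethylsilyloxy)elema-1,3,11(13)-trien-12,8α-olide | C=C[C@]1(C)[C@H](OC(=O)/C(C)=C\C)[C@@H]2OC(=O)C(=C)[C@H]2[C@@H](O[Si](CC)(CC)CC)[C@H]1C(C)=C | intermediate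
30 | 9α-angeloyloxy-15-hydroxy-6β-(triethylsilyloxy)elema-1,3,11(13)-trien-12,8α-olide | C=C[C@]1(C)[C@H](OC(=O)/C(C)=C\C)[C@@H]2OC(=O)C(=C)[C@H]2[C@@H](O[Si](CC)(CC)CC)[C@H]1C(=C)CO | intermediate
31 | 9α-angeloyloxy-15-oxo-6β-(triethylsilyloxy)elema-1,3,11(13)-trien-12,8α-olide | C=C[C@]1(C)[C@H](OC(=O)/C(C)=C\C)[C@@H]2OC(=O)C(=C)[C@H]2[C@@H](O[Si](CC)(CC)CC)[C@H]1C(=C)C=O | intermediate
32 | 9α-angeloyloxy-6β-hydroxy-15-oxoelema-1,3,11(13)-trien-12,8α-olide, (3aS,4S,5R,6S,7S,7aR) (CNP0320538.1) | C=C[C@]1(C)[C@H](OC(=O)/C(C)=C\C)[C@@H]2OC(=O)C(=C)[C@H]2[C@@H](O)[C@H]1C(=C)C=O | target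

**Step count and risks**
Total step count: 17. Longest linear sequence: 15 steps (1 → 32 through steps 1–5, 7 and 9–17).

Steps most likely to fail:

1. Step 9 (boron‑tethered ring‑closing metathesis). What may go wrong: closure of a seven‑membered ring onto a 1,1‑disubstituted olefin may be slow and lose to oligomerisation, and the discrimination between the two diastereotopic isopropenyl groups (control of C5) may be weak. The fallback sets out from 14 and comes back at 19. 14 is exchanged with commercial dibutyl vinylboronate to the mixed vinylboronic ester F1. F1 is closed with Grubbs II catalyst to the better‑precedented six‑membered cyclic (Z)‑alkenylboronate F2, in whose half‑chair the lactonyl group at C6 and the spectator isopropenyl group at C5 sit trans‑pseudo‑equatorial. C2 is then inserted by Matteson homologation (BrCH2Cl, then n‑BuLi added last at −100 °C → rt, so that capture by boron outruns attack on the lactone; the alkenyl group migrates with retention of olefin geometry) to give the ring‑expanded cyclic allylboronate F3. Pinacol converts F3 into 19.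

2. Step 11 (key step). What may go wrong: the electrophilic chlorosulfonium species or HCl may attack the allylboronate (protodeboronation, allyl transfer to sulfur) before the aldehyde exists, or the amine base may epimerise the α‑acyloxy aldehyde at C8. The fallback sets out from 20 and comes back at 21 (and from there at 23 as in the main route). The primary silyl ether is cleaved selectively with PPTS in MeOH/CH2Cl2 at 0 °C to the primary alcohol F4. F4 is oxidised with Dess–Martin periodinane/NaHCO3 under neutral, amine‑free conditions, and the resulting aldehyde 21 is left in dilute solution to cyclise.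

3. Step 14 (angeloylation). What may go wrong: acylation of the neopentyl, axial C9 hydroxyl may be incomplete, and the activated angeloyl donor may isomerise (Z → E) to the tigloyl ester. The fallback sets out from 26 and comes back at 29. 26 is acylated with the unhindered, non‑isomerisable 2‑[bis(2,2,2‑trifluoroethoxy)phosphoryl]propanoic acid (EDC, DMAP, CH2Cl2) to the phosphonate ester F5. The (Z)‑olefin is then built on the molecule by Still–Gennari olefination of F5 with acetaldehyde (KHMDS, 18‑crown‑6, THF, −78 °C), which gives 29.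

Further compounds
F1 | step 9 | mixed butyl vinylboronic ester of 14 (O6–B(OBu)CH=CH2) | O=C1C[C@@H]([C@@H](OB(C=C)OCCCC)C(C(C)=C)C(C)=C)[C@H](CO[Si](CC)(CC)CC)O1
F2 | step 9 | 5,6-trans-2-butoxy-4-methyl-5-(prop-1-en-2-yl)-6-[(2R,3S)-5-oxo-2-{[(triethylsilyl)oxy]methyl}oxolan-3-yl]-5,6-dihydro-2H-1,2-oxaborinine | O=C1C[C@@H]([C@H]2OB(OCCCC)C=C(C)[C@@H]2C(C)=C)[C@H](CO[Si](CC)(CC)CC)O1
F3 | step 9 | 6,7-trans-2-butoxy-5-methyl-6-(prop-1-en-2-yl)-7-[(2R,3S)-5-oxo-2-{[(triethylsilyl)oxy]methyl}oxolan-3-yl]-2,3,6,7-tetrahydro-1,2-oxaborepine | O=C1C[C@@H]([C@H]2OB(OCCCC)CC=C(C)[C@@H]2C(C)=C)[C@H](CO[Si](CC)(CC)CC)O1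
F4 | step 11 | primary alcohol from 20 (C9–OH free, O6 silylated, (Z)-allyl pinacol boronate) | O=C1C[C@@H]([C@@H](O[Si](CC)(CC)CC)[C@@H](C(C)=C)/C(C)=C\CB2OC(C)(C)C(C)(C)O2)[C@H](CO)O1
F5 | step 14 | 9-O-{2-[bis(2,2,2-trifluoroethoxy)phosphoryl]propanoyl} ester of 26 | C=C[C@]1(C)[C@H](OC(=O)C(C)P(=O)(OCC(F)(F)F)OCC(F)(F)F)[C@@H]2OC(=O)C(=C)[C@H]2[C@@H](O[Si](CC)(CC)CC)[C@H]1C(C)=C
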